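**Retrosynthetic overview**
- The ten-membered ring is closed last, at C1–C10, by a Nozaki–Hiyama–Kishi reaction of a 2-bromoalkene with an aldehyde; this also creates C1.
- The C8 side-chain ester is attached before ring closure (Yamaguchi acylation), so the C1 hydroxyl never needs protection.
- Key bond C6–C7: an indium-mediated union of a (Z)-2-(bromomethyl)enoate, acting as an ester homoenolate (d3) equivalent, with the west enal. This forms the cis α-methylene-γ-butyrolactone first and sets C6 and C7 relative to C8.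
- East bromide from (R)-glyceraldehyde acetonide (2-bromoallylation, Morita–Baylis–Hillman, SN2′ bromination); west enal from but-2-yne-1,4-diol by anti-carbomagnesiation; side-chain acid from (S)-glyceraldehyde acetonide by alkyne hydrocarboxylation.

Assumption: the SMILES is read as 1R,6S,7R,8S,3′R with a cis-fused lactone; positions use germacrane-type numbering (C1 carbinol, C4=C5 ring olefin, C6 lactone O–CH, C7, C8 ester O–CH, C10=C14, C11=C13, C12 lactone C=O, C15 acetoxymethyl).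

**West enal**

Step 1
Reactants: 1 but-2-yne-1,4-diol
Product: 2 4-[(tert-butyldimethylsilyl)oxy]but-2-yn-1-ol
Conditions: NaH (1.0 equiv), THF, 0 °C; then TBSCl (1.0 equiv), rt
Reagents that add atoms: tert-butyldimethylsilyl chloride, CC(C)(C)[Si](C)(C)Cl
Why: Monosilylation of a symmetrical diol through its sparingly soluble monosodium alkoxide (McDougal protocol) leaves one free hydroxyl to direct the next step.

Step 2
Reactants: 2 4-[(tert-butyldimethylsilyl)oxy]but-2-yn-1-ol, 3 2-(2-bromoethyl)-1,3-dioxolane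
Product: 6 (2E)-4-[(tert-butyldimethylsilyl)oxy]-2-[2-(1,3-dioxolan-2-yl)ethyl]but-2-en-1-ol, via Grignard reagent 4 (not isolated), via alkenylmagnesium chelate 5 (not isolated)
Conditions: 3 (3 equiv), Mg, THF, 25 °C; then 2, CuI (10 mol %), THF, −20 °C → rt; aq. NH4Cl
Reagents that add atoms: none
Why: Hydroxyl-directed, CuI-catalysed anti-carbomagnesiation of a propargylic alcohol puts the alkyl group on the carbon next to the free CH2OH and magnesium on the distal carbon in a five-membered chelate, so protonation gives the olefin with C15 trans to C6 (C3 cis to C6), the geometry of the target ring olefin.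

Step 3
Reactants: 6 (2E)-4-[(tert-butyldimethylsilyl)oxy]-2-[2-(1,3-dioxolan-2-yl)ethyl]but-2-en-1-ol
Product: 7 (2E)-4-[(tert-butyldimethylsilyl)oxy]-2-[2-(1,3-dioxolan-2-yl)ethyl]but-2-en-1-yl acetate
Conditions: Ac2O, pyridine, DMAP (cat.), CH2Cl2, 0 °C → rt
Reagents that add atoms: acetic anhydride, CC(=O)OC(C)=O
Why: Standard DMAP-catalysed acetylation of the only free (primary allylic) hydroxyl installs the C15 acetate of the target.

Step 4
Reactants: 7 (2E)-4-[(tert-butyldimethylsilyl)oxy]-2-[2-(1,3-dioxolan-2-yl)ethyl]but-2-en-1-yl acetate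
Product: 8 (2E)-2-[2-(1,3-dioxolan-2-yl)ethyl]-4-hydroxybut-2-en-1-yl acetate
Conditions: HF·pyridine, pyridine, THF, 0 °C → rt
Reagents that add atoms: none
Why: Buffered fluoride desilylation removes the primary TBS ether without touching the acetate or the dioxolane, and the trans arrangement of the two oxygenated carbons rules out acetyl migration.

Step 5
Reactants: 8 (2E)-2-[2-(1,3-dioxolan-2-yl)ethyl]-4-hydroxybut-2-en-1-yl acetate
Product: 9 (2E)-2-[2-(1,3-dioxolan-2-yl)ethyl]-4-oxobut-2-en-1-yl acetate (west enal)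
Conditions: MnO2 (15 equiv), CH2Cl2, rt
Reagents that add atoms: none
Why: Neutral MnO2 oxidation of a primary allylic alcohol gives the enal without isomerising the trisubstituted olefin, as in nerol to neral.

**East bromide**

Step 6
Reactants: 10 (R)-2,2-dimethyl-1,3-dioxolane-4-carbaldehyde, 11 2,3-dibromoprop-1-ene
Product: 13 (1S)-3-bromo-1-[(4R)-2,2-dimethyl-1,3-dioxolan-4-yl]but-3-en-1-ol, via allylzinc bromide 12 (not isolated)
Conditions: zinc dust, THF/sat. aq. NH4Cl, 0 °C → rt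
Reagents that add atoms: none
Why: Barbier 2-bromoallylation in which zinc inserts only into the allylic C–Br bond and Felkin–Anh addition anti to the dioxolane C–O bond gives the anti (1S) adduct as major isomer (minor syn isomer removed by chromatography), which fixes C8.

Step 7
Reactants: 13 (1S)-3-bromo-1-[(4R)-2,2-dimethyl-1,3-dioxolan-4-yl]but-3-en-1-ol
Product: 14 (4R)-4-{(1S)-3-bromo-1-[(4-methoxybenzyl)oxy]but-3-en-1-yl}-2,2-dimethyl-1,3-dioxolane
Conditions: NaH, PMBCl, Bu4NI (cat.), THF/DMF, 0 °C → rt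
Reagents that add atoms: 4-methoxybenzyl chloride, COc1ccc(CCl)cc1
Why: Williamson etherification protects the C8 oxygen with a group that survives acid, periodate, amine and bromination conditions and is later removed oxidatively under neutral conditions.

Step 8
Reactants: 14 (4R)-4-{(1S)-3-bromo-1-[(4-methoxybenzyl)oxy]but-3-en-1-yl}-2,2-dimethyl-1,3-dioxolane
Product: 15 (2S)-4-bromo-2-[(4-methoxybenzyl)oxy]pent-4-enal
Conditions: H5IO6 (1.5 equiv), EtOAc, rt; used crude
Reagents that add atoms: none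
Why: Periodic acid hydrolyses the terminal acetonide and cleaves the liberated 1,2-diol in one pot (glycol cleavage), giving the α-alkoxy aldehyde without epimerising it.

Step 9
Reactants: 15 (2S)-4-bromo-2-[(4-methoxybenzyl)oxy]pent-4-enal, 16 methyl acrylate
Product: 17 methyl (4S)-6-bromo-3-hydroxy-4-[(4-methoxybenzyl)oxy]-2-methylidenehept-6-enoate (both C3 epimers)
Conditions: DABCO (1.0 equiv), MeOH (cat.), neat 16 (5 equiv), rt, 2–3 d
Reagents that add atoms: none
Why: Morita–Baylis–Hillman reaction, for which α-alkoxy aldehydes are among the most reactive partners; the new carbinol centre is irrelevant because it is transposed in the next step.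

Step 10
Reactants: 17 methyl (4S)-6-bromo-3-hydroxy-4-[(4-methoxybenzyl)oxy]-2-methylidenehept-6-enoate
Product: 18 methyl (2Z,4S)-6-bromo-2-(bromomethyl)-4-[(4-methoxybenzyl)oxy]hepta-2,6-dienoate
Conditions: NBS, Me2S, CH2Cl2, 0 °C → rt
Reagents that add atoms: N-bromosuccinimide, O=C1CCC(=O)N1Br
Why: The alkoxysulfonium derivative of the Morita–Baylis–Hillman alcohol is displaced by bromide in SN2′ fashion to give the thermodynamically preferred (Z)-2-(bromomethyl)enoate (C8 cis to CH2Br, trans to the ester).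

**Side-chain acid**

Step 11
Reactants: 19 (S)-2,2-dimethyl-1,3-dioxolane-4-carbaldehyde
Product: 20 (4R)-4-ethynyl-2,2-dimethyl-1,3-dioxolane
Conditions: dimethyl (1-diazo-2-oxopropyl)phosphonate, K2CO3, MeOH, 0 °C → rt
Reagents that add atoms: dimethyl (1-diazo-2-oxopropyl)phosphonate, COP(=O)(OC)C(=[N+]=[N-])C(C)=O
Why: Ohira–Bestmann (Seyferth–Gilbert) homologation converts the aldehyde into the terminal alkyne under conditions known to preserve the glyceraldehyde stereocentre (the descriptor changes from S to R only through priorities).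

Step 12
Reactants: 20 (4R)-4-ethynyl-2,2-dimethyl-1,3-dioxolane
Product: 21 2-[(4R)-2,2-dimethyl-1,3-dioxolan-4-yl]prop-2-enoic acid
Conditions: Pd(OAc)2 (0.5 mol %), 2-(diphenylphosphino)pyridine (10 mol %), MsOH (5 mol %), CO (20 bar), THF/H2O, 50 °C
Reagents that add atoms: carbon monoxide, [C-]#[O+]; water, O
Why: Palladium-catalysed Markovnikov hydrocarboxylation of a terminal alkyne with the pyridylphosphine system gives the branched 2-substituted acrylic acid, and the excess basic ligand buffers the acid so the acetonide survives.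

**Fragment union and endgame**

Step 13
Reactants: 18 methyl (2Z,4S)-6-bromo-2-(bromomethyl)-4-[(4-methoxybenzyl)oxy]hepta-2,6-dienoate, 9 (2E)-2-[2-(1,3-dioxolan-2-yl)ethyl]-4-oxobut-2-en-1-yl acetate
Product: 24 (4R,5S)-5-[(1E)-2-(acetoxymethyl)-4-(1,3-dioxolan-2-yl)but-1-en-1-yl]-4-{(1S)-3-bromo-1-[(4-methoxybenzyl)oxy]but-3-en-1-yl}-3-methylideneoxolan-2-one, via allylindium dibromide 22 (not isolated), via open hydroxy ester 23 (not isolated)
Conditions: indium powder (1.5 equiv), THF/H2O (1:1), rt; then CSA (5 mol %), CH2Cl2, rt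
Reagents that add atoms: none
Why: Indium inserts into the allylic C–Br bond to give a 2-(methoxycarbonyl)allylindium, an ester homoenolate (β-acyl carbanion, d3) equivalent, so that C7, natively the electrophilic β-carbon of the enoate, attacks the electrophilic carbonyl carbon C6 of 9 (Barbier-type carbonyl 2-(alkoxycarbonyl)allylation); the Z-γ-substituted reagent reacts through a chair transition state to give the 6,7-syn adduct and hence the cis-lactone after acid-catalysed lactonisation, while the C8 centre (H eclipsing C7=C11 to avoid allylic 1,3-strain, the PMB-ether oxygen either coordinated to indium or turned away from the incoming aldehyde) exposes the face that leads to 6S,7R.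

Step 14
Reactants: 24 (4R,5S)-5-[(1E)-2-(acetoxymethyl)-4-(1,3-dioxolan-2-yl)but-1-en-1-yl]-4-{(1S)-3-bromo-1-[(4-methoxybenzyl)oxy]but-3-en-1-yl}-3-methylideneoxolan-2-one
Product: 25 (4R,5S)-5-[(1E)-2-(acetoxymethyl)-4-(1,3-dioxolan-2-yl)but-1-en-1-yl]-4-[(1S)-3-bromo-1-hydroxybut-3-en-1-yl]-3-methylideneoxolan-2-one
Conditions: DDQ (1.3 equiv), CH2Cl2/pH 7 phosphate buffer (10:1), 0 °C → rt
Reagents that add atoms: none
Why: Oxidative PMB cleavage under buffered neutral conditions frees the C8 hydroxyl without opening or translactonising the 6,12-lactone and without touching the acetal, acetate or alkenyl bromide.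

Step 15
Reactants: 25 (4R,5S)-5-[(1E)-2-(acetoxymethyl)-4-(1,3-dioxolan-2-yl)but-1-en-1-yl]-4-[(1S)-3-bromo-1-hydroxybut-3-en-1-yl]-3-methylideneoxolan-2-one, 21 2-[(4R)-2,2-dimethyl-1,3-dioxolan-4-yl]prop-2-enoic acid
Product: 27 (1S)-1-{(3R,4S... see list)}: (4R,5S)-5-[(1E)-2-(acetoxymethyl)-4-(1,3-dioxolan-2-yl)but-1-en-1-yl]-4-[(1S)-3-bromo-1-({2-[(4R)-2,2-dimethyl-1,3-dioxolan-4-yl]prop-2-enoyl}oxy)but-3-en-1-yl]-3-methylideneoxolan-2-one, via mixed anhydride 26 (not isolated)
Conditions: 21, 2,4,6-trichlorobenzoyl chloride, Et3N, THF, rt; then 25, DMAP, toluene, rt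
Reagents that add atoms: none
Why: Yamaguchi esterification acylates the hindered secondary C8 alcohol with retention, DMAP attacking the less hindered acryloyl carbonyl of the mixed anhydride, and acyl transfer at rt is faster than base-induced translactonisation.

Step 16
Reactants: 27 (4R,5S)-5-[(1E)-2-(acetoxymethyl)-4-(1,3-dioxolan-2-yl)but-1-en-1-yl]-4-[(1S)-3-bromo-1-({2-[(4R)-2,2-dimethyl-1,3-dioxolan-4-yl]prop-2-enoyl}oxy)but-3-en-1-yl]-3-methylideneoxolan-2-one
Product: 28 (4R,5S)-5-[(1E)-2-(acetoxymethyl)-5-oxopent-1-en-1-yl]-4-[(1S)-3-bromo-1-{[(3R)-3,4-dihydroxy-2-methylidenebutanoyl]oxy}but-3-en-1-yl]-3-methylideneoxolan-2-one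
Conditions: 1 M aq. HCl/THF (1:4), rt
Reagents that add atoms: water, O
Why: Dilute aqueous acid hydrolyses both the dioxolane acetal and the acetonide in one operation while the allylic acetate, the two esters, the lactone and the alkenyl bromide are stable under these conditions.

Step 17
Reactants: 28 (4R,5S)-5-[(1E)-2-(acetoxymethyl)-5-oxopent-1-en-1-yl]-4-[(1S)-3-bromo-1-{[(3R)-3,4-dihydroxy-2-methylidenebutanoyl]oxy}but-3-en-1-yl]-3-methylideneoxolan-2-one
Product: 30 target CNP0245550.1, (1R,6S,7R,8S)-15-acetoxy-1-hydroxy-8-{[(3R)-3,4-dihydroxy-2-methylidenebutanoyl]oxy}germacra-4E,10(14),11(13)-trien-12,6-olide, via alkenylchromium dichloride 29 (not isolated)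
Conditions: CrCl2 (10 equiv), NiCl2 (0.2 equiv), DMSO/THF, 2 mM (slow addition of 28), rt → 40 °C; aq. sodium serinate work-up
Reagents that add atoms: none
Why: Nozaki–Hiyama–Kishi macrocyclisation, in which zerovalent nickel activates the 2-bromoalkene, transmetalation gives an alkenylchromium that adds only to the aldehyde (free hydroxyls, esters and the methylene lactone are tolerated) and closes the ten-membered ring; C1 is set under substrate control by the rigid cis-lactone/Z-olefin segment, with peripheral attack expected to favour 1R, and this is the least secure stereochemical prediction of the route (the C1 epimer is separable).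

**Compound list**

1 | but-2-yne-1,4-diol | OCC#CCO | starting material
2 | 4-[(tert-butyldimethylsilyl)oxy]but-2-yn-1-ol | OCC#CCO[Si](C)(C)C(C)(C)C | intermediate
3 | 2-(2-bromoethyl)-1,3-dioxolane | BrCCC1OCCO1 | starting material
4 | [2-(1,3-dioxolan-2-yl)ethyl]magnesium bromide | Br[Mg]CCC1OCCO1 | intermediate (not isolated)
5 | 4-[2-(1,3-dioxolan-2-yl)ethyl]-3-{[(tert-butyldimethylsilyl)oxy]methyl}-2,5-dihydro-1,2-oxamagnesole (alkenylmagnesium alkoxide chelate) | [Mg]1OCC(CCC2OCCO2)=C1CO[Si](C)(C)C(C)(C)C | intermediate (not isolated)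
6 | (2E)-4-[(tert-butyldimethylsilyl)oxy]-2-[2-(1,3-dioxolan-2-yl)ethyl]but-2-en-1-ol | OC/C(CCC1OCCO1)=C/CO[Si](C)(C)C(C)(C)C | intermediate
7 | (2E)-4-[(tert-butyldimethylsilyl)oxy]-2-[2-(1,3-dioxolan-2-yl)ethyl]but-2-en-1-yl acetate | CC(=O)OC/C(CCC1OCCO1)=C/CO[Si](C)(C)C(C)(C)C | intermediate
8 | (2E)-2-[2-(1,3-dioxolan-2-yl)ethyl]-4-hydroxybut-2-en-1-yl acetate | CC(=O)OC/C(CCC1OCCO1)=C/CO | intermediate
9 | (2E)-2-[2-(1,3-dioxolan-2-yl)ethyl]-4-oxobut-2-en-1-yl acetate (west enal) | CC(=O)OC/C(CCC1OCCO1)=C/C=O | intermediate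
10 | (R)-2,2-dimethyl-1,3-dioxolane-4-carbaldehyde | O=C[C@H]1COC(C)(C)O1 | starting material
11 | 2,3-dibromoprop-1-ene | C=C(Br)CBr | starting material
12 | (2-bromoprop-2-en-1-yl)zinc bromide | C=C(Br)C[Zn]Br | intermediate (not isolated)
13 | (1S)-3-bromo-1-[(4R)-2,2-dimethyl-1,3-dioxolan-4-yl]but-3-en-1-ol | C=C(Br)C[C@H](O)[C@H]1COC(C)(C)O1 | intermediate
14 | (4R)-4-{(1S)-3-bromo-1-[(4-methoxybenzyl)oxy]but-3-en-1-yl}-2,2-dimethyl-1,3-dioxolane | C=C(Br)C[C@H](OCc1ccc(OC)cc1)[C@H]2COC(C)(C)O2 | intermediate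
15 | (2S)-4-bromo-2-[(4-methoxybenzyl)oxy]pent-4-enal | C=C(Br)C[C@H](OCc1ccc(OC)cc1)C=O | intermediate
16 | methyl acrylate | C=CC(=O)OC | starting material
17 | methyl (4S)-6-bromo-3-hydroxy-4-[(4-methoxybenzyl)oxy]-2-methylidenehept-6-enoate (C3 epimers) | C=C(Br)C[C@H](OCc1ccc(OC)cc1)C(O)C(=C)C(=O)OC | intermediate
18 | methyl (2Z,4S)-6-bromo-2-(bromomethyl)-4-[(4-methoxybenzyl)oxy]hepta-2,6-dienoate (east bromide) | C=C(Br)C[C@H](OCc1ccc(OC)cc1)/C=C(\CBr)C(=O)OC | intermediate
19 | (S)-2,2-dimethyl-1,3-dioxolane-4-carbaldehyde | O=C[C@@H]1COC(C)(C)O1 | starting material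
20 | (4R)-4-ethynyl-2,2-dimethyl-1,3-dioxolane | C#C[C@@H]1COC(C)(C)O1 | intermediate
21 | 2-[(4R)-2,2-dimethyl-1,3-dioxolan-4-yl]prop-2-enoic acid | C=C(C(=O)O)[C@@H]1COC(C)(C)O1 | intermediate
22 | allylindium reagent from 18, drawn as the dibromide (indium on C13) | C=C(Br)C[C@H](OCc1ccc(OC)cc1)/C=C(\C[In](Br)Br)C(=O)OC | intermediate (not isolated)
23 | methyl (3S,4S,5E)-6-(acetoxymethyl)-3-{(1S)-3-bromo-1-[(4-methoxybenzyl)oxy]but-3-en-1-yl}-8-(1,3-dioxolan-2-yl)-4-hydroxy-2-methylideneoct-5-enoate (6,7-syn adduct) | C=C(C(=O)OC)[C@@H]([C@@H](O)/C=C(/COC(C)=O)CCC1OCCO1)[C@@H](OCc2ccc(OC)cc2)CC(Br)=C | intermediate (not isolated)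
24 | (4R,5S)-5-[(1E)-2-(acetoxymethyl)-4-(1,3-dioxolan-2-yl)but-1-en-1-yl]-4-{(1S)-3-bromo-1-[(4-methoxybenzyl)oxy]but-3-en-1-yl}-3-methylideneoxolan-2-one (cis-lactone; 6S,7R,8S) | C=C1C(=O)O[C@@H](/C=C(/COC(C)=O)CCC2OCCO2)[C@H]1[C@@H](OCc3ccc(OC)cc3)CC(Br)=C | intermediate
25 | (4R,5S)-5-[(1E)-2-(acetoxymethyl)-4-(1,3-dioxolan-2-yl)but-1-en-1-yl]-4-[(1S)-3-bromo-1-hydroxybut-3-en-1-yl]-3-methylideneoxolan-2-one | C=C1C(=O)O[C@@H](/C=C(/COC(C)=O)CCC2OCCO2)[C@H]1[C@@H](O)CC(Br)=C | intermediate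
26 | 2-[(4R)-2,2-dimethyl-1,3-dioxolan-4-yl]prop-2-enoic 2,4,6-trichlorobenzoic anhydride | C=C(C(=O)OC(=O)c1c(Cl)cc(Cl)cc1Cl)[C@@H]2COC(C)(C)O2 | intermediate (not isolated)
27 | (4R,5S)-5-[(1E)-2-(acetoxymethyl)-4-(1,3-dioxolan-2-yl)but-1-en-1-yl]-4-[(1S)-3-bromo-1-({2-[(4R)-2,2-dimethyl-1,3-dioxolan-4-yl]prop-2-enoyl}oxy)but-3-en-1-yl]-3-methylideneoxolan-2-one | C=C1C(=O)O[C@@H](/C=C(/COC(C)=O)CCC2OCCO2)[C@H]1[C@@H](OC(=O)C(=C)[C@@H]3COC(C)(C)O3)CC(Br)=C | intermediate
28 | (4R,5S)-5-[(1E)-2-(acetoxymethyl)-5-oxopent-1-en-1-yl]-4-[(1S)-3-bromo-1-{[(3R)-3,4-dihydroxy-2-methylidenebutanoyl]oxy}but-3-en-1-yl]-3-methylideneoxolan-2-one (seco aldehyde) | C=C1C(=O)O[C@@H](/C=C(/COC(C)=O)CCC=O)[C@H]1[C@@H](OC(=O)C(=C)[C@@H](O)CO)CC(Br)=C | intermediate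
29 | alkenylchromium dichloride from 28 (chromium on C10) | C=C1C(=O)O[C@@H](/C=C(/COC(C)=O)CCC=O)[C@H]1[C@@H](OC(=O)C(=C)[C@@H](O)CO)CC(=C)[Cr](Cl)Cl | intermediate (not isolated)
30 | CNP0245550.1, (1R,6S,7R,8S)-15-acetoxy-1-hydroxy-8-{[(3R)-3,4-dihydroxy-2-methylidenebutanoyl]oxy}germacra-4E,10(14),11(13)-trien-12,6-olide | C=C1C(=O)O[C@H]2/C=C(/COC(C)=O)CC[C@@H](O)C(=C)C[C@H](OC(=O)C(=C)[C@@H](O)CO)[C@@H]12 | target

**Step count**

Total: 17 steps. Longest linear sequence: 10 steps (1 → 2 → 6 → 7 → 8 → 9 → 24 → 25 → 27 → 28 → 30; the branch from 10 through 18 is equally long).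

**Three steps most likely to fail**

Step 13 (key union). The risks are reductive 1,4-elimination of the allylindium with loss of the C8 ether, and insufficient facial control by C8. The fallback replaces the reductive metalation by an isolable allylboron reagent. It sets out from 17: acetylation (Ac2O, DMAP) gives the Morita–Baylis–Hillman acetate F1. Borylation with bis(pinacolato)diboron and Pd2(dba)3 in toluene at 50 °C (the allylic acetate ionises much faster than zerovalent palladium inserts into the 2-bromoalkene) gives the primary allylboronate F2, with C8 cis to CH2B. Sc(OTf)3-catalysed allylboration of 9 through a closed chair transition state then gives the syn adduct, which lactonises in the same pot. The route is rejoined at 24.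

Step 17 (macrocyclisation and C1). The risks are a sluggish alkenyl bromide, interference by the free diol, and the wrong C1 epimer. The fallback closes the ring before the side chain is attached, so that C1 can be corrected. It sets out from 24: 1 M aq. HCl/THF gives the aldehyde F3, and CrCl2/NiCl2 macrocyclisation (a Kishi oxazoline–sulfonamide ligand can be used here, since no free diol is present) gives the macrocyclic allylic alcohol F4 as whatever C1 mixture forms. Dess–Martin oxidation gives the enone F5, and reduction with (S)-2-methyl-CBS-oxazaborolidine and catecholborane (alkenyl as the large group) gives the 1R alcohol F6. TESCl/imidazole gives the triethylsilyl ether F7, DDQ gives the C8 alcohol F8, and Yamaguchi acylation with 26 (from 21) gives the ester F9. AcOH/THF/H2O then removes the silyl ether and the acetonide together. The route is rejoined at 30.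

Step 2 (carbomagnesiation). The risk is a low yield with a functionalised primary alkyl Grignard reagent. The fallback builds the same olefin by trans-hydroalumination and cross-coupling. It sets out from 2: NaAlH2(OCH2CH2OMe)2 in THF followed by iodine gives the vinyl iodide F10 (iodine cis to the free CH2OH). 2-Vinyl-1,3-dioxolane and 9-BBN give the B-alkyl borane F11, and Suzuki–Miyaura coupling with F10 (Pd(dppf)Cl2, AsPh3, aq. K3PO4, DMF) gives with retention the allylic alcohol F12. MnO2 gives the silyloxy enal F13, HF·pyridine gives the hydroxy enal F14, and acetylation (Ac2O, pyridine) completes the sequence. The route is rejoined at 9.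

**Further compounds**

F1 | step 13 | methyl (4S)-3-acetoxy-6-bromo-4-[(4-methoxybenzyl)oxy]-2-methylidenehept-6-enoate | C=C(Br)C[C@H](OCc1ccc(OC)cc1)C(OC(C)=O)C(=C)C(=O)OC
F2 | step 13 | methyl (2E,4S)-6-bromo-4-[(4-methoxybenzyl)oxy]-2-[(4,4,5,5-tetramethyl-1,3,2-dioxaborolan-2-yl)methyl]hepta-2,6-dienoate | C=C(Br)C[C@H](OCc1ccc(OC)cc1)/C=C(\CB2OC(C)(C)C(C)(C)O2)C(=O)OC
F3 | step 17 | (4R,5S)-5-[(1E)-2-(acetoxymethyl)-5-oxopent-1-en-1-yl]-4-{(1S)-3-bromo-1-[(4-methoxybenzyl)oxy]but-3-en-1-yl}-3-methylideneoxolan-2-one | C=C1C(=O)O[C@@H](/C=C(/COC(C)=O)CCC=O)[C@H]1[C@@H](OCc2ccc(OC)cc2)CC(Br)=C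
F4 | step 17 | (6S,7R,8S)-15-acetoxy-1-hydroxy-8-[(4-methoxybenzyl)oxy]germacra-4E,10(14),11(13)-trien-12,6-olide, C1 epimer mixture | C=C1C(=O)O[C@H]2/C=C(/COC(C)=O)CCC(O)C(=C)C[C@H](OCc3ccc(OC)cc3)[C@@H]12
F5 | step 17 | (6S,7R,8S)-15-acetoxy-8-[(4-methoxybenzyl)oxy]-1-oxogermacra-4E,10(14),11(13)-trien-12,6-olide | C=C1C(=O)O[C@H]2/C=C(/COC(C)=O)CCC(=O)C(=C)C[C@H](OCc3ccc(OC)cc3)[C@@H]12
F6 | step 17 | (1R,6S,7R,8S)-15-acetoxy-1-hydroxy-8-[(4-methoxybenzyl)oxy]germacra-4E,10(14),11(13)-trien-12,6-olide | C=C1C(=O)O[C@H]2/C=C(/COC(C)=O)CC[C@@H](O)C(=C)C[C@H](OCc3ccc(OC)cc3)[C@@H]12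
F7 | step 17 | (1R,6S,7R,8S)-15-acetoxy-8-[(4-methoxybenzyl)oxy]-1-[(triethylsilyl)oxy]germacra-4E,10(14),11(13)-trien-12,6-olide | C=C1C(=O)O[C@H]2/C=C(/COC(C)=O)CC[C@@H](O[Si](CC)(CC)CC)C(=C)C[C@H](OCc3ccc(OC)cc3)[C@@H]12
F8 | step 17 | (1R,6S,7R,8S)-15-acetoxy-8-hydroxy-1-[(triethylsilyl)oxy]germacra-4E,10(14),11(13)-trien-12,6-olide | C=C1C(=O)O[C@H]2/C=C(/COC(C)=O)CC[C@@H](O[Si](CC)(CC)CC)C(=C)C[C@H](O)[C@@H]12
F9 | step 17 | (1R,6S,7R,8S)-15-acetoxy-8-({2-[(4R)-2,2-dimethyl-1,3-dioxolan-4-yl]prop-2-enoyl}oxy)-1-[(triethylsilyl)oxy]germacra-4E,10(14),11(13)-trien-12,6-olide | C=C1C(=O)O[C@H]2/C=C(/COC(C)=O)CC[C@@H](O[Si](CC)(CC)CC)C(=C)C[C@H](OC(=O)C(=C)[C@@H]3COC(C)(C)O3)[C@@H]12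
F10 | step 2 | (2Z)-4-[(tert-butyldimethylsilyl)oxy]-3-iodobut-2-en-1-ol | OC/C=C(\I)CO[Si](C)(C)C(C)(C)C
F11 | step 2 | 9-[2-(1,3-dioxolan-2-yl)ethyl]-9-borabicyclo[3.3.1]nonane | C1CCC2CCCC1B2CCC1OCCO1
F12 | step 2 | (2E)-3-{[(tert-butyldimethylsilyl)oxy]methyl}-5-(1,3-dioxolan-2-yl)pent-2-en-1-ol | OC/C=C(\CCC1OCCO1)CO[Si](C)(C)C(C)(C)C
F13 | step 2 | (2E)-3-{[(tert-butyldimethylsilyl)oxy]methyl}-5-(1,3-dioxolan-2-yl)pent-2-enal | O=C/C=C(\CCC1OCCO1)CO[Si](C)(C)C(C)(C)C
F14 | step 2 | (2E)-5-(1,3-dioxolan-2-yl)-3-(hydroxymethyl)pent-2-enal | O=C/C=C(\CCC1OCCO1)CO
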